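All nine hydroxyls of rings A to D (positions 1, 3 and 5 of ring A; 3 and 5 of rings B, C and D) lie ortho or para to a diaryl ether oxygen. Each is therefore disconnected to a formyl group, which first activates a C–F carbon for SNAr ether formation and is then exchanged for oxygen. One ninefold Baeyer–Villiger oxidation with aryl migration, followed by formate methanolysis, installs all nine C–O bonds without closing a ring. Its substrate is a nonaformyl pentaaryl ether whose ring E carries three benzyl ethers, built by four SNAr couplings.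

Key step: step 18

**Remarks on the chemistry**

- Rings are lettered A to E from the 2,4,6-trihydroxyphenoxy end. In rings B to E, position 1 is the carbon bonded to the ether oxygen that points towards ring A. The ether carbons are position 2 of ring A, positions 1 and 4 of rings B and D, positions 1 and 2 of ring C, and position 1 of ring E.
- Assumption: 4-fluoro-3,5-dimethylphenol, 1-fluoro-2,4-dimethylbenzene and 3,4,5-trihydroxybenzaldehyde are bought.
- The nonaformyl precursor and the nonaphenol product of the key step were compared ring by ring with the target. Their nine formyl groups and nine free hydroxyls sit exactly where the target has the hydroxyls of rings A to D.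
- Each fluorophenol unit enters as its bis(dimethyl acetal). The phenoxide nucleophile therefore never carries an activated fluoride, so the chain cannot oligomerise. The acid work-up then unmasks the formyl groups that arm the new terminal fluoride.
- Ring A is joined last, because its ether carbon, flanked by three formyl groups, is the one most open to aryloxide exchange.

Step 1
Reactants: 1 2-fluoro-1,3,5-trimethylbenzene
Product: 2 1,3,5-tris(dibromomethyl)-2-fluorobenzene
Conditions: NBS (6.6 equiv), AIBN (cat.), PhCF3, reflux, visible light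
Reagents that add atoms: N-bromosuccinimide, O=C1CCC(=O)N1Br
Why: Wohl–Ziegler radical bromination should take each benzylic methyl to the gem-dibromide and stop there, since a third bromine on the same carbon is sterically and electronically disfavoured, as in the exhaustive side-chain bromination of mesitylene.

Step 2
Reactants: 2 1,3,5-tris(dibromomethyl)-2-fluorobenzene
Product: 3 2-fluorobenzene-1,3,5-tricarbaldehyde
Conditions: AgNO3 (6.6 equiv), acetone/H2O, 50 °C, dark
Reagents that add atoms: water, O
Why: Silver-assisted hydrolysis of benzal bromides should give the three aldehydes under acidic conditions in which water is too weak a nucleophile to displace the activated fluoride.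

Step 3
Reactants: 4 4-fluoro-3,5-dimethylphenol
Product: 5 4-fluoro-3,5-dimethylphenyl acetate
Conditions: Ac2O, pyridine, DMAP (cat.), CH2Cl2, rt
Reagents that add atoms: acetic anhydride, CC(=O)OC(C)=O
Why: O-Acetylation (nucleophilic acyl substitution) turns the phenol into an ester that resists nuclear bromination and oxidation under the radical conditions of step 4.

Step 4
Reactants: 5 4-fluoro-3,5-dimethylphenyl acetate
Product: 6 3,5-bis(dibromomethyl)-4-fluorophenyl acetate
Conditions: NBS (4.4 equiv), AIBN (cat.), PhCF3, reflux, visible light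
Reagents that add atoms: N-bromosuccinimide, O=C1CCC(=O)N1Br
Why: Wohl–Ziegler bromination should convert both methyl groups next to fluorine into dibromomethyl groups, the acetoxy-substituted ring being too deactivated for nuclear bromination under radical conditions.

Step 5
Reactants: 6 3,5-bis(dibromomethyl)-4-fluorophenyl acetate
Product: 8 4-fluoro-3,5-bis(dimethoxymethyl)phenol, via sodium 3,5-bis(dibromomethyl)-4-fluorophenolate 7 (not isolated)
Conditions: NaOMe (8 equiv), MeOH, reflux; then AcOH to pH 7
Reagents that add atoms: sodium methoxide, [Na+].[O-]C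
Why: Methoxide first cleaves the aryl acetate by transesterification and then converts both benzal bromide groups into dimethyl acetals by double nucleophilic substitution (the classical benzal halide to acetal conversion), the phenoxide formed at the outset keeping the fluoride inert.

Step 6
Reactants: 8 4-fluoro-3,5-bis(dimethoxymethyl)phenol
Product: 10 2-fluoro-5-(prop-2-en-1-yloxy)benzene-1,3-dicarbaldehyde, via allyl ether bis(dimethyl acetal) 9 (not isolated)
Conditions: allyl bromide, K2CO3, DMF, rt; then 1 M HCl, THF, rt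
Reagents that add atoms: allyl bromide, C=CCBr; water, O
Why: Williamson etherification of a phenoxide whose fluoride is unactivated while the aldehydes are masked, followed by acid hydrolysis of the acetals, should give the ring B electrophile with its phenol oxygen blocked.

Step 7
Reactants: 11 1-fluoro-2,4-dimethylbenzene
Product: 14 2-fluoro-3,5-dimethylphenol, via (2-fluoro-3,5-dimethylphenyl)lithium 12 (not isolated), via dimethyl (2-fluoro-3,5-dimethylphenyl)boronate 13 (not isolated)
Conditions: sec-BuLi, TMEDA, THF, −78 °C; B(OMe)3, −78 °C to rt; H2O2 (30%), AcOH, 0 °C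
Reagents that add atoms: hydrogen peroxide, OO
Why: Fluorine-directed ortho-lithiation can occur only at position 6 of 11, the single ring hydrogen next to fluorine, and borylation followed by oxidative 1,2-shift from boron to oxygen should deliver the phenol as one regioisomer.

Step 8
Reactants: 14 2-fluoro-3,5-dimethylphenol
Product: 15 2-fluoro-3,5-dimethylphenyl acetate
Conditions: Ac2O, pyridine, DMAP (cat.), CH2Cl2, rt
Reagents that add atoms: acetic anhydride, CC(=O)OC(C)=O
Why: O-Acetylation protects the phenol and deactivates the ring ahead of the radical bromination, as in step 3.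

Step 9
Reactants: 15 2-fluoro-3,5-dimethylphenyl acetate
Product: 16 3,5-bis(dibromomethyl)-2-fluorophenyl acetate
Conditions: NBS (4.4 equiv), AIBN (cat.), PhCF3, reflux, visible light
Reagents that add atoms: N-bromosuccinimide, O=C1CCC(=O)N1Br
Why: Wohl–Ziegler bromination should give the bis(gem-dibromide), benzylic hydrogen abstraction outrunning attack on the acetoxy- and fluoro-deactivated ring.

Step 10
Reactants: 16 3,5-bis(dibromomethyl)-2-fluorophenyl acetate
Product: 18 2-fluoro-3,5-bis(dimethoxymethyl)phenol, via sodium 3,5-bis(dibromomethyl)-2-fluorophenolate 17 (not isolated)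
Conditions: NaOMe (8 equiv), MeOH, reflux; then AcOH to pH 7
Reagents that add atoms: sodium methoxide, [Na+].[O-]C
Why: As in step 5, acetate methanolysis and benzal bromide to acetal substitution occur in one operation, the ortho phenoxide shielding the fluoride from methoxide.

Step 11
Reactants: 19 3,4,5-trihydroxybenzaldehyde
Product: 20 3,4,5-tris(benzyloxy)benzaldehyde
Conditions: BnBr (3.3 equiv), K2CO3, DMF, 60 °C
Reagents that add atoms: benzyl bromide, BrCc1ccccc1
Why: Threefold Williamson O-benzylation of the phenoxides is routine, the formyl group being untouched by carbonate.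

Step 12
Reactants: 20 3,4,5-tris(benzyloxy)benzaldehyde
Product: 22 3,4,5-tris(benzyloxy)phenol, via 3,4,5-tris(benzyloxy)phenyl formate 21 (not isolated)
Conditions: mCPBA, CH2Cl2, rt; aq. NaHCO3 wash; then K2CO3 (cat.), MeOH, rt
Reagents that add atoms: 3-chloroperoxybenzoic acid, O=C(OO)c1cccc(Cl)c1
Why: Baeyer–Villiger (Dakin-type) oxidation of an electron-rich benzaldehyde proceeds with aryl migration because the para benzyloxy group stabilises the migrating carbon, and the formate is methanolysed to the phenol.

Step 13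
Reactants: 10 2-fluoro-5-(prop-2-en-1-yloxy)benzene-1,3-dicarbaldehyde; 18 2-fluoro-3,5-bis(dimethoxymethyl)phenol
Product: 24 2-(2-fluoro-3,5-diformylphenoxy)-5-(prop-2-en-1-yloxy)benzene-1,3-dicarbaldehyde, via ring C bis(dimethyl acetal) diaryl ether 23 (not isolated)
Conditions: Cs2CO3, MeCN, Ar, rt to 40 °C; then 1 M HCl, THF, rt
Reagents that add atoms: water, O
Why: SNAr of the phenoxide of 18 at the fluoride of 10, activated by two ortho formyl groups, forms the ether between position 4 of ring B and position 1 of ring C without oligomerisation because the nucleophile has no activated fluoride, and acid hydrolysis of the acetals then arms the ring C fluoride.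

Step 14
Reactants: 24 ring B–C fluoride tetraaldehyde; 8 4-fluoro-3,5-bis(dimethoxymethyl)phenol
Product: 26 2-[2-(4-fluoro-3,5-diformylphenoxy)-3,5-diformylphenoxy]-5-(prop-2-en-1-yloxy)benzene-1,3-dicarbaldehyde, via ring D bis(dimethyl acetal) triaryl ether 25 (not isolated)
Conditions: Cs2CO3, MeCN, Ar, rt to 50 °C; then 1 M HCl, THF, rt
Reagents that add atoms: water, O
Why: SNAr at the ring C fluoride of 24, activated by one ortho and one para formyl group, should outrun attack at the ring B ether carbon because fluorine accelerates the rate-determining addition far more than an aryloxy group does, and acid work-up unmasks the ring D formyl groups.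

Step 15
Reactants: 26 ring B–C–D fluoride hexaaldehyde; 22 3,4,5-tris(benzyloxy)phenol
Product: 27 allyl-capped tetraaryl ether hexaaldehyde (26 with the ring D fluorine replaced by the 3,4,5-tris(benzyloxy)phenoxy group)
Conditions: Cs2CO3, MeCN, Ar, rt
Reagents that add atoms: none
Why: SNAr of the electron-rich phenoxide of 22 at the ring D fluoride, which lies between two formyl groups and should react well ahead of any ether carbon of 26.

Step 16
Reactants: 27 allyl-capped tetraaryl ether hexaaldehyde
Product: 28 tetraaryl ether phenol hexaaldehyde (free hydroxyl at position 1 of ring B)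
Conditions: Pd(PPh3)4 (5 mol%), 4-MeC6H4SO2Na, THF/MeOH, rt; then dilute HCl
Reagents that add atoms: none
Why: Tsuji–Trost deallylation, in which zerovalent palladium ionises the allyl aryl ether and the sulfinate traps the π-allyl complex as a sulfone, runs near neutrality and should leave the six aldehydes, the benzyl ethers and the diaryl ethers alone.

Step 17
Reactants: 28 tetraaryl ether phenol hexaaldehyde; 3 2-fluorobenzene-1,3,5-tricarbaldehyde (1.3 equiv)
Product: 29 nonaformyl pentaaryl ether with ring E as its tribenzyl ether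
Conditions: Cs2CO3 (1.1 equiv), MeCN/DMSO, 4 Å MS, Ar, 0 °C to rt
Reagents that add atoms: none
Why: SNAr at a fluoride flanked by two ortho and one para formyl group is fast even with the weakly nucleophilic ring B phenoxide, and since ring A enters last its labile ether carbon never meets a foreign phenoxide.

Step 18
Reactants: 29 nonaformyl pentaaryl ether
Product: 31 nonaphenol pentaaryl ether (ring E tribenzyl ether), via nonaformate 30 (not isolated)
Conditions: mCPBA (dried, 20 equiv), CH2Cl2, 0 °C to rt, dark; Me2S; then HCl (0.1 M), MeOH (degassed), Ar, rt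
Reagents that add atoms: 3-chloroperoxybenzoic acid, O=C(OO)c1cccc(Cl)c1
Why: Proposed new method: each formyl group adds the peracid to give a Criegee-type peroxyhemiacetal, which collapses by 1,2-shift of the aryl carbon to oxygen with loss of 3-chlorobenzoate, giving nine aryl formates that acid-catalysed methanolysis then cleaves. The closest known reaction is the Baeyer–Villiger (Dakin-type) oxidation of an ortho- or para-aryloxybenzaldehyde to the phenol, practised on one or two formyl groups per substrate. No ring is closed and no stereocentre is formed. The selectivity needed is aryl over hydride migration in all nine adducts; it should be secured because every formyl-bearing carbon has an ether oxygen lone pair ortho or para to it (the oxygen on position 2 of ring A for the formyl groups at positions 1, 3 and 5 of that ring; the oxygen on position 4 of rings B and D and on position 2 of ring C for the formyl groups at positions 3 and 5 of those rings), which stabilises the electron-deficient migrating carbon, while the other formyl groups of the same ring sit meta to it and act only inductively. Each formate formed replaces an acceptor by a donor, so the rings should migrate more readily as the oxidation proceeds, the first event on ring A being the slowest. Acidic methanolysis under argon is chosen over a basic cleavage to keep the electron-rich nonaphenol from autoxidation, and the benzyl ethers of ring E are expected to survive both stages.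

Step 19
Reactants: 31 nonaphenol tribenzyl ether
Product: 32 target dodecaphenol (CNP0227069.0)
Conditions: H2 (1 atm), Pd/C (10%), MeOH/EtOAc (degassed), rt
Reagents that add atoms: none
Why: Catalytic hydrogenolysis of the three benzyl ethers is neutral and should leave the diaryl ethers and free phenols untouched.

**Compound list**

1 | 2-fluoro-1,3,5-trimethylbenzene | Cc1cc(C)c(F)c(C)c1 | starting material
2 | 1,3,5-tris(dibromomethyl)-2-fluorobenzene | Fc1c(C(Br)Br)cc(C(Br)Br)cc1C(Br)Br | intermediate
3 | 2-fluorobenzene-1,3,5-tricarbaldehyde (ring A electrophile) | O=Cc1cc(C=O)c(F)c(C=O)c1 | intermediate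
4 | 4-fluoro-3,5-dimethylphenol | Cc1cc(O)cc(C)c1F | starting material
5 | 4-fluoro-3,5-dimethylphenyl acetate | CC(=O)Oc1cc(C)c(F)c(C)c1 | intermediate
6 | 3,5-bis(dibromomethyl)-4-fluorophenyl acetate | CC(=O)Oc1cc(C(Br)Br)c(F)c(C(Br)Br)c1 | intermediate
7 | sodium 3,5-bis(dibromomethyl)-4-fluorophenolate | [Na+].[O-]c1cc(C(Br)Br)c(F)c(C(Br)Br)c1 | intermediate
8 | 4-fluoro-3,5-bis(dimethoxymethyl)phenol (masked ring D unit) | COC(OC)c1cc(O)cc(C(OC)OC)c1F | intermediate
9 | 2-fluoro-1,3-bis(dimethoxymethyl)-5-(prop-2-en-1-yloxy)benzene | C=CCOc1cc(C(OC)OC)c(F)c(C(OC)OC)c1 | intermediate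
10 | 2-fluoro-5-(prop-2-en-1-yloxy)benzene-1,3-dicarbaldehyde (ring B electrophile) | C=CCOc1cc(C=O)c(F)c(C=O)c1 | intermediate
11 | 1-fluoro-2,4-dimethylbenzene | Cc1ccc(F)c(C)c1 | starting material
12 | (2-fluoro-3,5-dimethylphenyl)lithium | [Li]c1cc(C)cc(C)c1F | intermediate
13 | dimethyl (2-fluoro-3,5-dimethylphenyl)boronate | COB(OC)c1cc(C)cc(C)c1F | intermediate
14 | 2-fluoro-3,5-dimethylphenol | Cc1cc(C)c(F)c(O)c1 | intermediate
15 | 2-fluoro-3,5-dimethylphenyl acetate | CC(=O)Oc1cc(C)cc(C)c1F | intermediate
16 | 3,5-bis(dibromomethyl)-2-fluorophenyl acetate | CC(=O)Oc1cc(C(Br)Br)cc(C(Br)Br)c1F | intermediate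
17 | sodium 3,5-bis(dibromomethyl)-2-fluorophenolate | [Na+].[O-]c1cc(C(Br)Br)cc(C(Br)Br)c1F | intermediate
18 | 2-fluoro-3,5-bis(dimethoxymethyl)phenol (masked ring C unit) | COC(OC)c1cc(O)c(F)c(C(OC)OC)c1 | intermediate
19 | 3,4,5-trihydroxybenzaldehyde | O=Cc1cc(O)c(O)c(O)c1 | starting material
20 | 3,4,5-tris(benzyloxy)benzaldehyde | O=Cc1cc(OCc2ccccc2)c(OCc2ccccc2)c(OCc2ccccc2)c1 | intermediate
21 | 3,4,5-tris(benzyloxy)phenyl formate | O=COc1cc(OCc2ccccc2)c(OCc2ccccc2)c(OCc2ccccc2)c1 | intermediate
22 | 3,4,5-tris(benzyloxy)phenol (ring E unit) | Oc1cc(OCc2ccccc2)c(OCc2ccccc2)c(OCc2ccccc2)c1 | intermediate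
23 | 2-[2-fluoro-3,5-bis(dimethoxymethyl)phenoxy]-5-(prop-2-en-1-yloxy)benzene-1,3-dicarbaldehyde | C=CCOc1cc(C=O)c(Oc2cc(C(OC)OC)cc(C(OC)OC)c2F)c(C=O)c1 | intermediate
24 | 2-(2-fluoro-3,5-diformylphenoxy)-5-(prop-2-en-1-yloxy)benzene-1,3-dicarbaldehyde (ring B–C fluoride) | C=CCOc1cc(C=O)c(Oc2cc(C=O)cc(C=O)c2F)c(C=O)c1 | intermediate
25 | 2-{2-[4-fluoro-3,5-bis(dimethoxymethyl)phenoxy]-3,5-diformylphenoxy}-5-(prop-2-en-1-yloxy)benzene-1,3-dicarbaldehyde | C=CCOc1cc(C=O)c(Oc2cc(C=O)cc(C=O)c2Oc2cc(C(OC)OC)c(F)c(C(OC)OC)c2)c(C=O)c1 | intermediate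
26 | 2-[2-(4-fluoro-3,5-diformylphenoxy)-3,5-diformylphenoxy]-5-(prop-2-en-1-yloxy)benzene-1,3-dicarbaldehyde (ring B–C–D fluoride) | C=CCOc1cc(C=O)c(Oc2cc(C=O)cc(C=O)c2Oc2cc(C=O)c(F)c(C=O)c2)c(C=O)c1 | intermediate
27 | 2-(2-{3,5-diformyl-4-[3,4,5-tris(benzyloxy)phenoxy]phenoxy}-3,5-diformylphenoxy)-5-(prop-2-en-1-yloxy)benzene-1,3-dicarbaldehyde | C=CCOc1cc(C=O)c(Oc2cc(C=O)cc(C=O)c2Oc2cc(C=O)c(Oc3cc(OCc4ccccc4)c(OCc4ccccc4)c(OCc4ccccc4)c3)c(C=O)c2)c(C=O)c1 | intermediate
28 | 2-(2-{3,5-diformyl-4-[3,4,5-tris(benzyloxy)phenoxy]phenoxy}-3,5-diformylphenoxy)-5-hydroxybenzene-1,3-dicarbaldehyde | Oc1cc(C=O)c(Oc2cc(C=O)cc(C=O)c2Oc2cc(C=O)c(Oc3cc(OCc4ccccc4)c(OCc4ccccc4)c(OCc4ccccc4)c3)c(C=O)c2)c(C=O)c1 | intermediate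
29 | nonaformyl pentaaryl ether (formyl at positions 1, 3 and 5 of ring A and at positions 3 and 5 of rings B, C and D; ring E 3,4,5-tribenzyloxy) | O=Cc1cc(C=O)c(Oc2cc(C=O)c(Oc3cc(C=O)cc(C=O)c3Oc3cc(C=O)c(Oc4cc(OCc5ccccc5)c(OCc5ccccc5)c(OCc5ccccc5)c4)c(C=O)c3)c(C=O)c2)c(C=O)c1 | intermediate
30 | nonaformate pentaaryl ether (formyloxy at the same nine positions; ring E 3,4,5-tribenzyloxy) | O=COc1cc(OC=O)c(Oc2cc(OC=O)c(Oc3cc(OC=O)cc(OC=O)c3Oc3cc(OC=O)c(Oc4cc(OCc5ccccc5)c(OCc5ccccc5)c(OCc5ccccc5)c4)c(OC=O)c3)c(OC=O)c2)c(OC=O)c1 | intermediate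
31 | nonaphenol pentaaryl ether, ring E tribenzyl ether | Oc1cc(O)c(Oc2cc(O)c(Oc3cc(O)cc(O)c3Oc3cc(O)c(Oc4cc(OCc5ccccc5)c(OCc5ccccc5)c(OCc5ccccc5)c4)c(O)c3)c(O)c2)c(O)c1 | intermediate
32 | CNP0227069.0 (dodecaphenol pentaaryl ether, achiral) | Oc1cc(O)c(Oc2cc(O)c(Oc3cc(O)cc(O)c3Oc3cc(O)c(Oc4cc(O)c(O)c(O)c4)c(O)c3)c(O)c2)c(O)c1 | target

**Total steps:** 19.
**Longest linear sequence:** 11 steps (steps 3, 4, 5, 6, 13, 14, 15, 16, 17, 18, 19 from 4; the line from 11 through steps 7 to 10 and 13 to 19 is equally long).

**Steps most likely to fail**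

1. Step 18 (Proposed new method). What may go wrong: hydride instead of aryl migration in the first peracid adducts on the electron-poor ring A, stalling at partly oxidised stages, or slow oxidation of the electron-rich ring E by the excess peracid. Fallback with known chemistry, setting out from 29: ninefold addition of MeMgBr (THF, −78 °C) should give the nona(1-hydroxyethyl) pentaaryl ether F1 as a mixture of diastereomers. Dess–Martin periodinane oxidation then gives the nonaacetyl pentaaryl ether F2. Baeyer–Villiger oxidation of the nine aryl methyl ketones (mCPBA, TFA cat., CH2Cl2) follows; here aryl migrates in preference to methyl and no hydride can migrate, so the nonaacetate pentaaryl ether F3 should form. Methanolysis with HCl in MeOH under argon comes back to the route at 31.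

2. Step 14. What may go wrong: slow substitution at the crowded ring C fluoride, which sits between a formyl group and the bulky ring B aryloxy group, so that aryloxide exchange at the ring B ether carbon or hydrolysis of the fluoride competes. Fallback, setting out from 18, forms the ether between rings C and D before ring B is present: allylation of 18 (allyl bromide, K2CO3, DMF) should give 2-fluoro-1,5-bis(dimethoxymethyl)-3-(prop-2-en-1-yloxy)benzene F4, and aqueous HCl then gives 4-fluoro-5-(prop-2-en-1-yloxy)benzene-1,3-dicarbaldehyde F5. SNAr with 8 (Cs2CO3, MeCN) gives the ring C–D diaryl ether bis(dimethyl acetal) F6 and, after acid, the ring C–D fluoride tetraaldehyde F7. SNAr with 22 gives the allyl-capped ring C–D–E triaryl ether F8, deallylation (Pd(PPh3)4, 4-MeC6H4SO2Na) gives the ring C–D–E triaryl ether phenol F9, and SNAr of F9 on 10 comes back to the route at 27.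

3. Step 1. What may go wrong: the sixfold radical bromination stopping short of, or running past, six bromines, or nuclear bromination, giving mixtures that cannot be separated. Fallback, setting out from 1: KMnO4 in aqueous pyridine at reflux should give 2-fluorobenzene-1,3,5-tricarboxylic acid F10. BH3·THF reduction gives (2-fluorobenzene-1,3,5-triyl)trimethanol F11. MnO2 in CH2Cl2/THF oxidises the three benzylic alcohols and comes back to the route at 3.

**Further compounds**

F1 | step 18 | nona(1-hydroxyethyl) pentaaryl ether, ring E tribenzyl ether (mixture of diastereomers) | CC(O)c1cc(C(C)O)c(Oc2cc(C(C)O)c(Oc3cc(C(C)O)cc(C(C)O)c3Oc3cc(C(C)O)c(Oc4cc(OCc5ccccc5)c(OCc5ccccc5)c(OCc5ccccc5)c4)c(C(C)O)c3)c(C(C)O)c2)c(C(C)O)c1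
F2 | step 18 | nonaacetyl pentaaryl ether, ring E tribenzyl ether | CC(=O)c1cc(C(C)=O)c(Oc2cc(C(C)=O)c(Oc3cc(C(C)=O)cc(C(C)=O)c3Oc3cc(C(C)=O)c(Oc4cc(OCc5ccccc5)c(OCc5ccccc5)c(OCc5ccccc5)c4)c(C(C)=O)c3)c(C(C)=O)c2)c(C(C)=O)c1
F3 | step 18 | nonaacetate pentaaryl ether, ring E tribenzyl ether | CC(=O)Oc1cc(OC(C)=O)c(Oc2cc(OC(C)=O)c(Oc3cc(OC(C)=O)cc(OC(C)=O)c3Oc3cc(OC(C)=O)c(Oc4cc(OCc5ccccc5)c(OCc5ccccc5)c(OCc5ccccc5)c4)c(OC(C)=O)c3)c(OC(C)=O)c2)c(OC(C)=O)c1
F4 | step 14 | 2-fluoro-1,5-bis(dimethoxymethyl)-3-(prop-2-en-1-yloxy)benzene | C=CCOc1cc(C(OC)OC)cc(C(OC)OC)c1F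
F5 | step 14 | 4-fluoro-5-(prop-2-en-1-yloxy)benzene-1,3-dicarbaldehyde | C=CCOc1cc(C=O)cc(C=O)c1F
F6 | step 14 | 4-[4-fluoro-3,5-bis(dimethoxymethyl)phenoxy]-5-(prop-2-en-1-yloxy)benzene-1,3-dicarbaldehyde | C=CCOc1cc(C=O)cc(C=O)c1Oc1cc(C(OC)OC)c(F)c(C(OC)OC)c1
F7 | step 14 | 4-(4-fluoro-3,5-diformylphenoxy)-5-(prop-2-en-1-yloxy)benzene-1,3-dicarbaldehyde | C=CCOc1cc(C=O)cc(C=O)c1Oc1cc(C=O)c(F)c(C=O)c1
F8 | step 14 | 4-{3,5-diformyl-4-[3,4,5-tris(benzyloxy)phenoxy]phenoxy}-5-(prop-2-en-1-yloxy)benzene-1,3-dicarbaldehyde | C=CCOc1cc(C=O)cc(C=O)c1Oc1cc(C=O)c(Oc2cc(OCc3ccccc3)c(OCc3ccccc3)c(OCc3ccccc3)c2)c(C=O)c1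
F9 | step 14 | 4-{3,5-diformyl-4-[3,4,5-tris(benzyloxy)phenoxy]phenoxy}-5-hydroxybenzene-1,3-dicarbaldehyde | Oc1cc(C=O)cc(C=O)c1Oc1cc(C=O)c(Oc2cc(OCc3ccccc3)c(OCc3ccccc3)c(OCc3ccccc3)c2)c(C=O)c1
F10 | step 1 | 2-fluorobenzene-1,3,5-tricarboxylic acid | OC(=O)c1cc(C(=O)O)c(F)c(C(=O)O)c1
F11 | step 1 | (2-fluorobenzene-1,3,5-triyl)trimethanol | OCc1cc(CO)c(F)c(CO)c1
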